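## Retrosynthetic overview

1. The target 2,5-dimethoxyquinone comes from double O-methylation of the 2,5-dihydroxy-3,6-bis(indolyl)-1,4-benzoquinone.
2. Both indole C3–quinone bonds are cut with reversed polarity at the ring. The enol carbons of 2,5-dihydroxy-1,4-benzoquinone (normally nucleophilic) become enolonium carbons in its bis(phenyliodonium) ylide and take two nucleophilic indole C3 carbons in one flask, hindered indole A first, then indole.
3. Indole A comes from 7-bromoindole: the C2 tert-prenyl group by allylboration of the electrophilic 3-chloroindolenine, the C7 prenyl group by Br–Li exchange and alkylation.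
4. No ring is formed. The quinone ring and both indole ring systems are bought and joined in the order quinone–indole A, then quinone–indole B.

Assumption: the target has no stereocentre and no stereogenic double bond, so it is one achiral compound and no enantiocontrol is needed.

## Route

Step 1
Reactants: 1 7-bromo-1H-indole
Product: 3 7-bromo-2-(2-methylbut-3-en-2-yl)-1H-indole, via 7-bromo-3-chloro-1H-indole 2 (not isolated)
Conditions: NCS (1.05 equiv), CH2Cl2, 0 °C → rt; then Et3N (2 equiv), B-prenyl-9-BBN (1.5 equiv, from 9-BBN + 3-methylbuta-1,2-diene, THF), −78 °C → rt; aq. NaHCO3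
Reagents that add atoms: B-(3-methylbut-2-en-1-yl)-9-borabicyclo[3.3.1]nonane CC(C)=CCB1C2CCCC1CCC2
Why: C3-chlorination gives 2, whose 3H-indolenine tautomer binds the borane at nitrogen and takes the allyl group at C2 through a six-membered transition state with allylic transposition, and loss of HCl re-aromatises (reverse prenylation of a chloroindolenine by allylboration); no stereocentre is formed.

Step 2
Reactants: 3 7-bromo-2-(2-methylbut-3-en-2-yl)-1H-indole
Product: 6 2-(2-methylbut-3-en-2-yl)-7-(3-methylbut-2-en-1-yl)-1H-indole (indole A), via N-potassio bromoindole 4 (not isolated), via 7-lithio-1-potassio indole 5 (not isolated)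
Conditions: KH (1.1 equiv), THF, 0 °C; t-BuLi (2.1 equiv), −78 °C; prenyl bromide (1.1 equiv), −78 °C → rt; H2O
Reagents that add atoms: prenyl bromide (1-bromo-3-methylbut-2-ene) CC(C)=CCBr
Why: The potassium indolide masks the NH so that t-BuLi does clean bromine–lithium exchange at C7, and the aryllithium, far more nucleophilic than the flanked indolide nitrogen, is alkylated at the primary carbon of prenyl bromide (halogen–metal exchange, then SN2 alkylation).

Step 3
Reactants: 7 2,5-dihydroxy-1,4-benzoquinone
Product: 8 2,5-dioxido-3,6-bis(phenyliodonio)-1,4-benzoquinone (bis(phenyliodonium) ylide)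
Conditions: PhI(OAc)2 (2.1 equiv), MeOH–CH2Cl2, 0 °C → rt, dark; filter the solid
Reagents that add atoms: (diacetoxyiodo)benzene CC(=O)OI(OC(C)=O)c1ccccc1
Why: Each enol carbon of the vinylogous acid attacks trivalent iodine and loses acetic acid to give a doubly stabilised iodonium ylide (standard iodonium-ylide formation from a 1,3-dicarbonyl-type C–H acid), which turns the two nucleophilic ring carbons into latent enolonium carbons.

Step 4
Reactants: 8 2,5-dioxido-3,6-bis(phenyliodonio)-1,4-benzoquinone; 6 2-(2-methylbut-3-en-2-yl)-7-(3-methylbut-2-en-1-yl)-1H-indole; 9 1H-indole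
Product: 11 2,5-dihydroxy-3-(1H-indol-3-yl)-6-[2-(2-methylbut-3-en-2-yl)-7-(3-methylbut-2-en-1-yl)-1H-indol-3-yl]-1,4-benzoquinone, via mono-indolyl iodonium ylide 10 (not isolated)
Conditions: 8 (2 equiv), BF3·OEt2 (0.5 equiv), CH2Cl2–MeCN, −20 °C, slow addition of 6 (1 equiv); then 9 (5 equiv), BF3·OEt2 (0.5 equiv), −20 °C → rt
Reagents that add atoms: none
Why: Proposed new method: BF3 binds the oxido oxygen and turns each ylide carbon into an α-iodonio enone carbon (an enolonium equivalent), indole C3 adds there and PhI leaves as a hypernucleofuge (addition–elimination or ligand coupling at trivalent iodine), the excess of 8 and the donor effect of the first indolyl group favour mono-coupling with 6 before indole takes the second site, and the low temperature holds back ring contraction; the closest known reaction type is the BF3-mediated arylation of hydroxyquinone phenyliodonium ylides by electron-rich arenes, here extended to a bis-ylide and two different indoles in one flask; no stereocentre is formed.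

Step 5
Reactants: 11 2,5-dihydroxy-3-(1H-indol-3-yl)-6-[2-(2-methylbut-3-en-2-yl)-7-(3-methylbut-2-en-1-yl)-1H-indol-3-yl]-1,4-benzoquinone
Product: 12 2,5-dimethoxy-3-(1H-indol-3-yl)-6-[2-(2-methylbut-3-en-2-yl)-7-(3-methylbut-2-en-1-yl)-1H-indol-3-yl]-1,4-benzoquinone (target)
Conditions: TMSCHN2 (2.5 equiv), MeOH–toluene 1:4, 0 °C → rt; AcOH quench
Reagents that add atoms: (trimethylsilyl)diazomethane C[Si](C)(C)C=[N+]=[N-]
Why: The two hydroxyquinone OH groups are vinylogous carboxylic acids and are O-methylated by diazoalkane esterification-type chemistry, while the far less acidic indole NH groups and the alkenes are untouched.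

## Compound list

1 | 7-bromo-1H-indole | Brc1cccc2cc[nH]c12 | starting material
2 | 7-bromo-3-chloro-1H-indole | Clc1c[nH]c2c(Br)cccc12 | intermediate
3 | 7-bromo-2-(2-methylbut-3-en-2-yl)-1H-indole | C=CC(C)(C)c1cc2cccc(Br)c2[nH]1 | intermediate
4 | potassium 7-bromo-2-(2-methylbut-3-en-2-yl)indol-1-ide | C=CC(C)(C)c1cc2cccc(Br)c2n1[K] | intermediate
5 | 7-lithio-1-potassio-2-(2-methylbut-3-en-2-yl)indole | C=CC(C)(C)c1cc2cccc([Li])c2n1[K] | intermediate
6 | 2-(2-methylbut-3-en-2-yl)-7-(3-methylbut-2-en-1-yl)-1H-indole (indole A) | C=CC(C)(C)c1cc2cccc(CC=C(C)C)c2[nH]1 | intermediate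
7 | 2,5-dihydroxy-1,4-benzoquinone | O=C1C=C(O)C(=O)C=C1O | starting material
8 | 2,5-dioxido-3,6-bis(phenyliodonio)cyclohexa-2,5-diene-1,4-dione | O=C1C([I+]c2ccccc2)=C([O-])C(=O)C([I+]c2ccccc2)=C1[O-] | intermediate
9 | 1H-indole | c1ccc2[nH]ccc2c1 | starting material
10 | 2-hydroxy-3-[2-(2-methylbut-3-en-2-yl)-7-(3-methylbut-2-en-1-yl)-1H-indol-3-yl]-5-oxido-6-(phenyliodonio)cyclohexa-2,5-diene-1,4-dione | O=C1C([I+]c2ccccc2)=C([O-])C(=O)C(c2c(C(C)(C)C=C)[nH]c3c(CC=C(C)C)cccc23)=C1O | intermediate
11 | 2,5-dihydroxy-3-(1H-indol-3-yl)-6-[2-(2-methylbut-3-en-2-yl)-7-(3-methylbut-2-en-1-yl)-1H-indol-3-yl]cyclohexa-2,5-diene-1,4-dione | C=CC(C)(C)c1[nH]c2c(CC=C(C)C)cccc2c1C1=C(O)C(=O)C(c2c[nH]c3ccccc23)=C(O)C1=O | intermediate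
12 | 2,5-dimethoxy-3-(1H-indol-3-yl)-6-[2-(2-methylbut-3-en-2-yl)-7-(3-methylbut-2-en-1-yl)-1H-indol-3-yl]cyclohexa-2,5-diene-1,4-dione | C=CC(C)(C)c1[nH]c2c(CC=C(C)C)cccc2c1C1=C(OC)C(=O)C(c2c[nH]c3ccccc23)=C(OC)C1=O | target

## Step count and risk

Total step count: 5.
Longest linear sequence: 4 steps (1 → 3 → 6 → 11 → 12); step 3 is a one-step side branch.

Most likely to fail, with one fallback each:

Step 4. The double enolonium arylation is new. The ylide may contract its ring, transfer phenyl, oxidise the indole, or couple twice with 6. The fallback gives up the iodonium ylide. It makes the same two bonds by acid-promoted conjugate addition of the indoles to a halo-quinone with re-oxidation, and puts the oxygen in last. It sets out from 6 and comes back at 11. With Ar = 2-(2-methylbut-3-en-2-yl)-7-(3-methylbut-2-en-1-yl)-1H-indol-3-yl: 6 and commercial 2,5-dichloro-1,4-benzoquinone (conc. HCl cat., THF, rt) give 2,5-dichloro-3-Ar-benzene-1,4-diol F1. DDQ oxidises it in the same flask to 2,5-dichloro-3-Ar-1,4-benzoquinone F2. Indole 9 under the same acid conditions adds at the last free ring carbon to give 2,5-dichloro-3-(1H-indol-3-yl)-6-Ar-benzene-1,4-diol F3. DDQ turns it into 2,5-dichloro-3-(1H-indol-3-yl)-6-Ar-1,4-benzoquinone F4. NaOH in MeOH–H2O at reflux, then acid, exchanges both chlorides for hydroxyl and gives 11.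

Step 1. The tautomer equilibrium of the 3-unsubstituted chloroindole and the bromine next to nitrogen may slow the allylboration. The fallback reverses the roles: a nucleophilic 2-borylindole and an electrophilic prenyl ester. It sets out from 1 and comes back at 3. Ir-catalysed C2–H borylation of 1 ([Ir(OMe)(cod)]2, cod = cycloocta-1,5-diene, 4,4′-di-tert-butyl-2,2′-bipyridine, B2pin2, THF, 60 °C) gives 7-bromo-2-(4,4,5,5-tetramethyl-1,3,2-dioxaborolan-2-yl)-1H-indole F5. A γ-selective allyl–aryl coupling with 3-methylbut-2-en-1-yl acetate follows (Pd(OAc)2, 1,10-phenanthroline, AgSbF6, 1,2-dichloroethane, 60 °C). Under cationic divalent palladium the aryl group is transferred to palladium, adds syn across the alkene and β-acetoxy elimination follows. This puts the aryl group on the dimethyl-bearing carbon and gives 3. The C–Br bond stays because no zerovalent palladium is formed.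

Step 2. N-alkylation or protonation of the dianion may compete with C7-alkylation. The fallback replaces the organolithium alkylation by a cross-coupling. It sets out from 3 and comes back at 6: Stille coupling of 3 with tributyl(3-methylbut-2-en-1-yl)stannane (Pd(PPh3)4, a zerovalent palladium complex, LiCl, DMF, 100 °C). It tolerates the free NH and delivers the linear prenyl group. No new compound is made (F0).

Further compounds
F1 | step 4 | 2,5-dichloro-3-[2-(2-methylbut-3-en-2-yl)-7-(3-methylbut-2-en-1-yl)-1H-indol-3-yl]benzene-1,4-diol | Oc1cc(Cl)c(O)c(-c2c(C(C)(C)C=C)[nH]c3c(CC=C(C)C)cccc23)c1Cl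
F2 | step 4 | 2,5-dichloro-3-[2-(2-methylbut-3-en-2-yl)-7-(3-methylbut-2-en-1-yl)-1H-indol-3-yl]cyclohexa-2,5-diene-1,4-dione | O=C1C=C(Cl)C(=O)C(c2c(C(C)(C)C=C)[nH]c3c(CC=C(C)C)cccc23)=C1Cl
F3 | step 4 | 2,5-dichloro-3-(1H-indol-3-yl)-6-[2-(2-methylbut-3-en-2-yl)-7-(3-methylbut-2-en-1-yl)-1H-indol-3-yl]benzene-1,4-diol | Oc1c(Cl)c(-c2c(C(C)(C)C=C)[nH]c3c(CC=C(C)C)cccc23)c(O)c(Cl)c1-c1c[nH]c2ccccc12
F4 | step 4 | 2,5-dichloro-3-(1H-indol-3-yl)-6-[2-(2-methylbut-3-en-2-yl)-7-(3-methylbut-2-en-1-yl)-1H-indol-3-yl]cyclohexa-2,5-diene-1,4-dione | O=C1C(c2c[nH]c3ccccc23)=C(Cl)C(=O)C(c2c(C(C)(C)C=C)[nH]c3c(CC=C(C)C)cccc23)=C1Cl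
F5 | step 1 | 7-bromo-2-(4,4,5,5-tetramethyl-1,3,2-dioxaborolan-2-yl)-1H-indole | CC1(C)OB(OC1(C)C)c1cc2cccc(Br)c2[nH]1
F0 | step 2 | none | none
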